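**Plan**

- Cuts: (a) the CH2–C(=O)Ph bond of the 1,3-diketone, made by a Baker–Venkataraman shift of a 5-O-benzoyl group onto the 6-acetyl CH3. (b) The C3=C4 double bond of the pyran ring, made by ring-closing metathesis. (c) C4a–C4 (formyl, then Wittig), O1–C2 (tertiary propargyl ether) and 7-O–CH3, back to symmetric 2,4,6-trihydroxyacetophenone.
- Enabling feature: C3=C4 is the only olefin of the target and is endocyclic in the six-membered pyran ring. C4 sits on aromatic C4a, C3 sits on the quaternary C2 bound to O1, and C4a and C8a are neighbours. Cutting this bond therefore leaves two terminal alkenes held side by side on the benzene ring.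
- Forward: the benzene ring is bought. O1–C2, O–CH3 and C4a–C4 are attached in steps 1–3, the two alkenes are unveiled in steps 4–5, the pyran ring closes in step 6, and the benzoyl carbon is joined to the acetyl carbon in steps 7–8.
- Regiocontrol: the 4-hydroxyl is the only one that cannot chelate to the acetyl group. The resulting 2,6-diol is symmetric and has only one mono-methyl ether. The last free phenol then directs formylation to its single open ortho carbon, which fixes the linear ring fusion.
- Stereochemistry: the target has no stereocentre, and its one alkene is cis because it lies in a six-membered ring.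

Key step: step 6

Assumption: the target is written and handled as its diketo tautomer. It will equilibrate with the chelated enol form, which changes nothing in the route.

**Step 1**
Reactants: 1 2,4,6-trihydroxyacetophenone; 2 3-chloro-3-methylbut-1-yne
Product: 3 1-{2,6-dihydroxy-4-[(2-methylbut-3-yn-2-yl)oxy]phenyl}ethan-1-one
Conditions: 2 (1.1 equiv), DBU (1.2 equiv), CuCl2·2H2O (1 mol %), MeCN, 0 °C
Reagents that add atoms: none
Why: Copper-catalysed O-alkylation of a phenoxide with a tertiary propargylic chloride is the standard entry to aryl 1,1-dimethylpropargyl ethers, and with about one equivalent of base it should occur at 4-OH, the most acidic hydroxyl and the only one that cannot hydrogen-bond to the acetyl oxygen.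

**Step 2**
Reactants: 3 1-{2,6-dihydroxy-4-[(2-methylbut-3-yn-2-yl)oxy]phenyl}ethan-1-one
Product: 4 1-{2-hydroxy-6-methoxy-4-[(2-methylbut-3-yn-2-yl)oxy]phenyl}ethan-1-one
Conditions: Me2SO4 (1.05 equiv), K2CO3 (1.1 equiv), acetone, 20 → 40 °C
Reagents that add atoms: dimethyl sulfate, COS(=O)(=O)OC
Why: Williamson O-methylation with a hard electrophile: the two hydroxyls of 3 are equivalent by symmetry, so only one mono-ether can form, and the remaining hydroxyl becomes locked in a strong hydrogen bond to the ketone and reacts much more slowly, which should stop the reaction after one methyl group.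

**Step 3**
Reactants: 4 1-{2-hydroxy-6-methoxy-4-[(2-methylbut-3-yn-2-yl)oxy]phenyl}ethan-1-one
Product: 6 3-acetyl-2-hydroxy-4-methoxy-6-[(2-methylbut-3-yn-2-yl)oxy]benzaldehyde, via hydroxymethyl phenol 5 (not isolated)
Conditions: MgCl2 (3 equiv), Et3N (4 equiv), (CH2O)n (7 equiv), THF, 65 °C; cold 1 M HCl wash
Reagents that add atoms: paraformaldehyde, reacting as formaldehyde, C=O
Why: Casnati–Skattebøl ortho-formylation: the magnesium phenoxide of 4 binds formaldehyde and passes it through a cyclic transition state only to a carbon ortho to the phenoxide oxygen, which here can only be C3 because C1 carries the acetyl group, and the magnesium alkoxide of 5 is then oxidised to the aldehyde by hydride transfer to a second formaldehyde, all in basic medium and well below the temperature at which the propargyl ether rearranges.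

**Step 4**
Reactants: 6 3-acetyl-2-hydroxy-4-methoxy-6-[(2-methylbut-3-yn-2-yl)oxy]benzaldehyde
Product: 7 3-acetyl-2-hydroxy-4-methoxy-6-[(2-methylbut-3-en-2-yl)oxy]benzaldehyde
Conditions: H2 (1 atm, stopped after 1 equiv), Pd/CaCO3 poisoned with Pb(OAc)2 (Lindlar catalyst), quinoline, EtOAc, 20 °C
Reagents that add atoms: none
Why: Lindlar semi-hydrogenation is the routine way from aryl 1,1-dimethylpropargyl ethers to 1,1-dimethylallyl ethers because the terminal alkyne displaces the product alkene from the poisoned palladium surface, and it is placed here because aldehyde and ketone are inert to it, whereas a styrene introduced earlier would compete for hydrogen.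

**Step 5**
Reactants: 7 3-acetyl-2-hydroxy-4-methoxy-6-[(2-methylbut-3-en-2-yl)oxy]benzaldehyde
Product: 8 1-{3-ethenyl-2-hydroxy-6-methoxy-4-[(2-methylbut-3-en-2-yl)oxy]phenyl}ethan-1-one
Conditions: Ph3PCH3Br (2.5 equiv), KOtBu (2.4 equiv), THF, 0 °C, then 7, 0 → 20 °C
Reagents that add atoms: methyltriphenylphosphonium bromide, C[P+](c1ccccc1)(c1ccccc1)c1ccccc1.[Br-]
Why: Wittig methylenation, known for salicylaldehydes when one extra equivalent of ylide is spent on the phenol; the acetyl group, crowded by two ortho oxygen substituents and deactivated by the conjugated phenoxide, should be left alone, and the low temperature spares the tertiary allyl ether.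

**Step 6**
Reactants: 8 1-{3-ethenyl-2-hydroxy-6-methoxy-4-[(2-methylbut-3-en-2-yl)oxy]phenyl}ethan-1-one
Product: 9 1-(5-hydroxy-7-methoxy-2,2-dimethyl-2H-chromen-6-yl)ethan-1-one
Conditions: RuCl2(=CHPh)(PCy3)(H2IMes) (second-generation Grubbs catalyst, 5 mol %), CH2Cl2 (0.01 M), argon sparge, 25 → 40 °C
Reagents that add atoms: none
Why: This is ring-closing olefin metathesis, the reaction type by which ortho-vinylaryl allyl ethers are routinely turned into 2H-chromenes. The ruthenium benzylidene first exchanges with the styrenic CH=CH2 on C4a, the resulting arylidene adds to the nearby CH=CH2 of the 1,1-dimethylallyl group to give a ruthenacyclobutane, and cycloreversion delivers the C3=C4 bond and Ru=CH2, which carries the chain while ethene escapes. The pyran ring closes as a six-membered ring from a 1,7-diene whose ends hang on the adjacent carbons C4a and C8a, and the two methyl groups on C2 push the alkene towards the styrene (Thorpe–Ingold effect), which offsets the crowding next to the quaternary carbon. No stereocentre is created, and the ring size allows only the cis alkene. Cyclisation must be faster than intermolecular metathesis of the styrene and than the [3,3] shift of the tertiary allyl ether to the free ortho carbon; the proximity of the two alkenes, high dilution, removal of ethene and a ceiling of 40 °C should secure both. The hydrogen-bonded phenol, the aryl ketone and the methyl ether neither bind nor destroy the catalyst, and the linear ring fusion is already fixed by the site of the vinyl group.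

**Step 7**
Reactants: 9 1-(5-hydroxy-7-methoxy-2,2-dimethyl-2H-chromen-6-yl)ethan-1-one; 10 benzoyl chloride
Product: 11 6-acetyl-7-methoxy-2,2-dimethyl-2H-chromen-5-yl benzoate
Conditions: 10 (1.3 equiv), Et3N (2 equiv), DMAP (10 mol %), CH2Cl2, 0 → 20 °C
Reagents that add atoms: none
Why: DMAP-catalysed O-benzoylation (nucleophilic acyl-transfer catalysis) is strong enough to overcome the hydrogen bond of the single hydroxyl to the ketone, and 9 offers no other nucleophilic site.

**Step 8**
Reactants: 11 6-acetyl-7-methoxy-2,2-dimethyl-2H-chromen-5-yl benzoate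
Product: 12 1-(5-hydroxy-7-methoxy-2,2-dimethyl-2H-chromen-6-yl)-3-phenylpropane-1,3-dione
Conditions: LiN(SiMe3)2 (2.5 equiv), THF, −78 → 0 °C; then 1 M HCl to pH 5, 0 °C
Reagents that add atoms: none
Why: Baker–Venkataraman rearrangement: the lithium enolate of the acetyl group attacks the neighbouring benzoate carbonyl through a six-membered cyclic alkoxide, which opens to the phenoxide and the stabilised diketone enolate (hence more than two equivalents of base), and a cold, weakly acidic quench should release 12 without cyclodehydration.

**Compound list**

1 | 2,4,6-trihydroxyacetophenone | CC(=O)c1c(O)cc(O)cc1O | starting material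
2 | 3-chloro-3-methylbut-1-yne | CC(C)(Cl)C#C | starting material
3 | 1-{2,6-dihydroxy-4-[(2-methylbut-3-yn-2-yl)oxy]phenyl}ethan-1-one | CC(=O)c1c(O)cc(OC(C)(C)C#C)cc1O | intermediate
4 | 1-{2-hydroxy-6-methoxy-4-[(2-methylbut-3-yn-2-yl)oxy]phenyl}ethan-1-one | CC(=O)c1c(OC)cc(OC(C)(C)C#C)cc1O | intermediate
5 | 1-{2-hydroxy-3-(hydroxymethyl)-6-methoxy-4-[(2-methylbut-3-yn-2-yl)oxy]phenyl}ethan-1-one (not isolated) | CC(=O)c1c(OC)cc(OC(C)(C)C#C)c(CO)c1O | intermediate
6 | 3-acetyl-2-hydroxy-4-methoxy-6-[(2-methylbut-3-yn-2-yl)oxy]benzaldehyde | CC(=O)c1c(OC)cc(OC(C)(C)C#C)c(C=O)c1O | intermediate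
7 | 3-acetyl-2-hydroxy-4-methoxy-6-[(2-methylbut-3-en-2-yl)oxy]benzaldehyde | CC(=O)c1c(OC)cc(OC(C)(C)C=C)c(C=O)c1O | intermediate
8 | 1-{3-ethenyl-2-hydroxy-6-methoxy-4-[(2-methylbut-3-en-2-yl)oxy]phenyl}ethan-1-one | CC(=O)c1c(OC)cc(OC(C)(C)C=C)c(C=C)c1O | intermediate
9 | 1-(5-hydroxy-7-methoxy-2,2-dimethyl-2H-chromen-6-yl)ethan-1-one | CC(=O)c1c(OC)cc2OC(C)(C)C=Cc2c1O | intermediate
10 | benzoyl chloride | O=C(Cl)c1ccccc1 | starting material
11 | 6-acetyl-7-methoxy-2,2-dimethyl-2H-chromen-5-yl benzoate | CC(=O)c1c(OC)cc2OC(C)(C)C=Cc2c1OC(=O)c1ccccc1 | intermediate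
12 | 1-(5-hydroxy-7-methoxy-2,2-dimethyl-2H-chromen-6-yl)-3-phenylpropane-1,3-dione | COc1cc2c(c(O)c1C(=O)CC(=O)c1ccccc1)C=CC(C)(C)O2 | target

Total step count: 8. Longest linear sequence: 8 (from 1 to 12).

**Steps most likely to fail**

**Step 3 (ortho-formylation).**
- What may go wrong: attack at the crowded carbon between the phenoxide and the tertiary ether may be sluggish. Two electron-rich rings may become methylene-bridged at the benzylic alcohol stage. The propargyl group may be lost or shifted by heat or Lewis acid.
- Fallback, from 4 back to 8: the carbon substituent is brought in by cross-coupling instead of formylation.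
- Electrophilic iodination of 4 (N-iodosuccinimide, MeCN, 0 °C) should give 1-{2-hydroxy-3-iodo-6-methoxy-4-[(2-methylbut-3-yn-2-yl)oxy]phenyl}ethan-1-one F1. In chelated 2-hydroxy-4,6-dialkoxyacetophenones this reaction favours the carbon ortho to the hydroxyl.
- Suzuki–Miyaura coupling with vinylboronic acid pinacol ester (PdCl2(dppf), K2CO3, dioxane–H2O, 60 °C) should then give 1-{3-ethenyl-2-hydroxy-6-methoxy-4-[(2-methylbut-3-yn-2-yl)oxy]phenyl}ethan-1-one F2.
- Lindlar semi-hydrogenation, stopped after one equivalent of hydrogen, leads to 8, so that 5, 6 and 7 are bypassed.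

**Step 6 (ring-closing metathesis).**
- What may go wrong: the alkene next to the quaternary carbon may engage too slowly. Intermolecular metathesis of the styrene, catalyst decay or the [3,3] shift of the allyl ether could then take over.
- Fallback, from 4 back to 9: the pyran ring is made by a pericyclic cascade instead of metathesis.
- Heating 4 in N,N-diethylaniline or xylene at about 140 °C should trigger the aryl propargyl ether Claisen shift to C3. This gives 1-[2,4-dihydroxy-6-methoxy-3-(3-methylbuta-1,2-dien-1-yl)phenyl]ethan-1-one F3, which reacts on in the flask by a 1,5-hydrogen shift and oxa-6π electrocyclisation to 9.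
- The chelated hydroxyl biases the shift towards C3. Regiocontrol is still weaker than in the main route, because the second ortho carbon is also open.

**Step 8 (acyl shift).**
- What may go wrong: the benzoyl group may be lost by simple cleavage instead of being transferred. The product may suffer retro-Claisen cleavage in base, or acid-induced cyclodehydration during the quench.
- Fallback, from 9 back to 12: the intramolecular shift is replaced by an intermolecular crossed Claisen condensation.
- The phenoxide–enolate dianion of 9 (LiN(SiMe3)2 or NaH, at least 3 equiv, THF) is C-acylated with methyl benzoate at 20 → 65 °C and then quenched cold at pH 5. Compound 11 is skipped, and no compound outside the list is made (F0).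

**Further compounds**

F1 | step 3 | 1-{2-hydroxy-3-iodo-6-methoxy-4-[(2-methylbut-3-yn-2-yl)oxy]phenyl}ethan-1-one | CC(=O)c1c(OC)cc(OC(C)(C)C#C)c(I)c1O
F2 | step 3 | 1-{3-ethenyl-2-hydroxy-6-methoxy-4-[(2-methylbut-3-yn-2-yl)oxy]phenyl}ethan-1-one | CC(=O)c1c(OC)cc(OC(C)(C)C#C)c(C=C)c1O
F3 | step 6 | 1-[2,4-dihydroxy-6-methoxy-3-(3-methylbuta-1,2-dien-1-yl)phenyl]ethan-1-one | CC(=O)c1c(OC)cc(O)c(C=C=C(C)C)c1O
F0 | step 8 | none | none
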